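Cuts: ring C (the seven-membered lactone) is opened at its C(=O)–O bond, then at the diaryl ether bond to the ring A carbon that lies between formyl and carboxyl. Ring D is opened at its O–CMe2 bond.
Enabling feature: ring B carries oxygen on three carbons in a 1,2,4 array, with its only CH between two of them. Its last two, adjacent carbons bear the methyl group and the ring D acyl carbon. The C(O)–C(O)–CH–C(O) run is a trioxygenated diene and the C(CH3)–C(acyl) pair is a methyl alkynyl ketone, so ring B is cut at C(OBn)–C(CH3) and C(OH)–C(acyl).
Forward order: ring B by Diels–Alder reaction and aromatization, then ring D by oxa-Michael closure. Ring A (made by metalation, bromination and carbonylation of an anisole) is joined by SNAr, and ring C is closed last by lactonization.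
The three ring B oxygens arrive as OH, OBn and OMe. This decides which one closes ring D, which becomes the ether and which becomes the ester.
Stereochemistry: the target has no stereocentre and no stereogenic double bond, and every transient centre is erased on the way.

Key step: step 5

Assumption: the benzyloxy keto ester and 3-fluoro-5-methylanisole are taken as catalogue compounds, and the silyl ketene acetal diene is used as the mixture of geometric isomers that its preparation delivers.

Step 1
Reactants: 1 methyl 4-(benzyloxy)-3-oxobutanoate
Product: 2 methyl (E)-4-(benzyloxy)-3-methoxybut-2-enoate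
Conditions: HC(OMe)3, H2SO4 (cat.), MeOH, 50 °C
Reagents that add atoms: trimethyl orthoformate, COC(OC)OC
Why: Acid-catalysed enol etherification with an orthoester: the ketone is ketalized and loses methanol toward the ester-activated CH2, which should give the conjugated E enol ether as with simple acetoacetates, the benzyl ether and the methyl ester being inert.

Step 2
Reactants: 2 methyl (E)-4-(benzyloxy)-3-methoxybut-2-enoate
Product: 4 1-(benzyloxy)-2,4-dimethoxy-4-(trimethylsilyloxy)buta-1,3-diene, via lithium dienolate 3 (not isolated)
Conditions: LiN(iPr)2 (LDA, commercial solution), THF, −78 °C; Me3SiCl, −78 °C to 0 °C; pentane, filtration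
Reagents that add atoms: chlorotrimethylsilane, C[Si](C)(C)Cl
Why: Gamma-deprotonation of the beta-methoxy enoate by LDA (the CH2 cis to the ester is allylic and oxygen-flanked) gives the extended enolate 3, the oxophilic chlorosilane traps it on oxygen as in the standard preparation of vinylketene silyl acetals, and the stabilized anion should not undergo Wittig rearrangement at this temperature.

Step 3
Reactants: 5 1-propynylmagnesium bromide; 6 3-methylbut-2-enal
Product: 7 6-methylhept-5-en-2-yn-4-ol (racemic)
Conditions: THF, 0 °C; aq NH4Cl
Reagents that add atoms: none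
Why: Grignard 1,2-addition of a hard alkynyl nucleophile to the aldehyde carbonyl of an enal, with no conjugate addition expected at the beta,beta-disubstituted position, and the racemic carbinol centre is removed in step 4.

Step 4
Reactants: 7 6-methylhept-5-en-2-yn-4-ol
Product: 8 6-methylhept-5-en-2-yn-4-one
Conditions: MnO2 (activated), CH2Cl2, rt
Reagents that add atoms: none
Why: MnO2 oxidation, selective for allylic and propargylic alcohols, should convert the doubly activated carbinol into the cross-conjugated ynone under neutral conditions that leave the alkyne and the alkene alone.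

Step 5
Reactants: 4 1-(benzyloxy)-2,4-dimethoxy-4-(trimethylsilyloxy)buta-1,3-diene; 8 6-methylhept-5-en-2-yn-4-one
Product: 11 1-[3-(benzyloxy)-6-hydroxy-4-methoxy-2-methylphenyl]-3-methylbut-2-en-1-one, via cyclohexadiene cycloadduct 9 (not isolated), via aryl trimethylsilyl ether 10 (not isolated)
Conditions: 4 (2 equiv), toluene (concentrated), 110 °C, sealed tube; then 1 M HCl, THF, 0 °C to rt
Reagents that add atoms: none
Why: The electron-rich diene 4 and the electron-poor alkyne of 8 combine in a normal-demand [4+2] cycloaddition that is concerted but highly asynchronous (its stepwise limit, Mukaiyama–Michael addition followed by closure onto the oxocarbenium ion, leads to the same skeleton), the benzyloxy-bearing terminus bonding to the methyl-bearing beta carbon and the ketene acetal carbon to the acyl-bearing alpha carbon to give 1,4-cyclohexadiene 9. The closest known reaction type is the benzannulation of Brassard- and Danishefsky-type oxygenated dienes with alkynones and alkynoates to give resorcinol derivatives. Ring B is thus closed in the intermolecular [4+2] mode with two new C–C bonds, after which 9 ionizes at its ketal carbon, expels methanol and loses the doubly allylic hydrogen geminal to OBn (net 1,4-elimination) to give 10, and dilute acid cleaves the Si–O bond to leave the phenol hydrogen-bonded to the ketone. No stereocentre survives, since the two sp3 ring carbons of 9 become aromatic, so the isomer mixture of 4 and the endo/exo question matter only for the rate, the isomer with OBn pointing outward being the faster one. Regioselectivity is required and is secured by the two ketene acetal oxygens and the 2-methoxy group, which all push electron density to the benzyloxy-bearing terminus and outweigh the single opposing benzyloxy donor, matched with the largest LUMO coefficient at the ynone beta carbon. Chemoselectivity is also required: the trisubstituted beta,beta-dimethyl alkene of 8 is too hindered and too electron-rich to compete with the alkyne, and benzyl alcohol cannot be lost in place of methanol because the ketal carbon carries no hydrogen.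

Step 6
Reactants: 11 1-[3-(benzyloxy)-6-hydroxy-4-methoxy-2-methylphenyl]-3-methylbut-2-en-1-one
Product: 12 6-(benzyloxy)-7-methoxy-2,2,5-trimethylchroman-4-one
Conditions: K2CO3 (0.3 equiv), MeOH, 50 °C
Reagents that add atoms: none
Why: Base-catalysed intramolecular oxa-Michael addition (6-endo-trig) of the only free hydroxyl to the beta,beta-dimethyl enone, the classical closure of o-hydroxyaryl 2-methylpropenyl ketones to 2,2-dimethylchroman-4-ones, which are the thermodynamic sink of this equilibrium.

Step 7
Reactants: 12 6-(benzyloxy)-7-methoxy-2,2,5-trimethylchroman-4-one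
Product: 13 6-hydroxy-7-methoxy-2,2,5-trimethylchroman-4-one
Conditions: H2 (1 atm), 10% Pd/C, EtOAc, rt
Reagents that add atoms: none
Why: Catalytic hydrogenolysis of a benzyl aryl ether, placed after ring D closure so that no alkene is left to be reduced, and mild enough at one atmosphere to spare the aryl ketone and the methyl ether.

Step 8
Reactants: 14 1-fluoro-3-methoxy-5-methylbenzene (3-fluoro-5-methylanisole)
Product: 16 2-fluoro-6-methoxy-4-methylbenzaldehyde, via aryllithium 15 (not isolated)
Conditions: n-BuLi, THF, −78 °C; DMF, −78 °C to 0 °C; 1 M HCl
Reagents that add atoms: N,N-dimethylformamide, CN(C)C=O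
Why: Directed ortho-metalation followed by formylation: the hydrogen between fluorine and methoxy is the most acidic and best coordinated site, aryllithium 15 does not lose LiF at −78 °C, and DMF delivers the formyl carbon.

Step 9
Reactants: 16 2-fluoro-6-methoxy-4-methylbenzaldehyde
Product: 17 3-bromo-2-fluoro-6-methoxy-4-methylbenzaldehyde
Conditions: NBS, MeCN, 0 °C to rt, dark
Reagents that add atoms: N-bromosuccinimide, O=C1CCC(=O)N1Br
Why: Electrophilic aromatic bromination governed by the methoxy group, which should direct to its para position (also ortho to F and CH3 and meta to CHO) in preference to the more crowded position between OCH3 and CH3, a polar solvent in the dark suppressing benzylic bromination.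

Step 10
Reactants: 17 3-bromo-2-fluoro-6-methoxy-4-methylbenzaldehyde
Product: 18 benzyl 2-fluoro-3-formyl-4-methoxy-6-methylbenzoate
Conditions: Pd(OAc)2 (5 mol %), Xantphos (6 mol %), CO (5 bar), BnOH (3 equiv), Et3N, toluene, 100 °C
Reagents that add atoms: carbon monoxide, [C-]#[O+]; benzyl alcohol, OCc1ccccc1
Why: Palladium-catalysed alkoxycarbonylation: zerovalent palladium formed in situ inserts into the C–Br bond, CO insertion gives the acylpalladium species and benzyl alcohol intercepts it, a sequence that tolerates aryl aldehydes and aryl fluorides because only a tertiary amine base is present.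

Step 11
Reactants: 13 6-hydroxy-7-methoxy-2,2,5-trimethylchroman-4-one; 18 benzyl 2-fluoro-3-formyl-4-methoxy-6-methylbenzoate
Product: 19 benzyl 3-formyl-4-methoxy-2-[(7-methoxy-2,2,5-trimethyl-4-oxochroman-6-yl)oxy]-6-methylbenzoate
Conditions: Cs2CO3, DMF, 60 °C
Reagents that add atoms: none
Why: Nucleophilic aromatic substitution by addition–elimination: the fluoride sits ortho to both the formyl and the ester group, whereas methoxy and methyl are meta to it and do not deactivate, so the caesium phenoxide formed at the only acidic site of 13 should displace it and fix the ether at O-6 of the chromanone.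

Step 12
Reactants: 19 benzyl 3-formyl-4-methoxy-2-[(7-methoxy-2,2,5-trimethyl-4-oxochroman-6-yl)oxy]-6-methylbenzoate
Product: 20 3-formyl-4-hydroxy-2-[(7-hydroxy-2,2,5-trimethyl-4-oxochroman-6-yl)oxy]-6-methylbenzoic acid
Conditions: BBr3 (8 equiv), CH2Cl2, −78 °C to rt; H2O
Reagents that add atoms: none
Why: Lewis-acid dealkylation in which BBr3 binds each ether or ester oxygen and bromide removes the alkyl group by SN2, so the benzyl ester, the formyl-chelated methyl ether of ring A and the methyl ether para to the ring D ketone fall in one operation, while the diaryl ether is inert, ring D can only reclose if it opens, and the absence of base and of soft nucleophiles rules out attack on the activated ring A carbon and Smiles migration of ring A to the neighbouring oxygen.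

Step 13
Reactants: 20 3-formyl-4-hydroxy-2-[(7-hydroxy-2,2,5-trimethyl-4-oxochroman-6-yl)oxy]-6-methylbenzoic acid
Product: 22 mollicellin A, via mixed trifluoroacetic anhydride 21 (not isolated)
Conditions: (CF3CO)2O, toluene–CH2Cl2, high dilution, 0 °C to rt; aq NaHCO3 wash
Reagents that add atoms: none
Why: Mixed-anhydride lactonization (7-exo-trig acyl substitution), the established closure of 2-(2-hydroxyaryloxy)benzoic acids to depsidones: the hindered acid is activated as 21 and taken by the neighbouring ring B hydroxyl, xanthone formation is blocked because both ring B positions ortho to the ether oxygen are substituted, and the ring A hydroxyl, tied to the formyl group by a hydrogen bond, is a poor competitor.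

Compound list
1 | methyl 4-(benzyloxy)-3-oxobutanoate | COC(=O)CC(=O)COCc1ccccc1 | starting material
2 | methyl (E)-4-(benzyloxy)-3-methoxybut-2-enoate | COC(=O)/C=C(/OC)COCc1ccccc1 | intermediate
3 | lithium dienolate of 2 (not isolated) | [Li+].COC([O-])=CC(OC)=COCc1ccccc1 | intermediate
4 | 1-(benzyloxy)-2,4-dimethoxy-4-(trimethylsilyloxy)buta-1,3-diene (mixture of geometric isomers) | COC(O[Si](C)(C)C)=CC(OC)=COCc1ccccc1 | intermediate
5 | 1-propynylmagnesium bromide | CC#C[Mg]Br | starting material
6 | 3-methylbut-2-enal | CC(C)=CC=O | starting material
7 | 6-methylhept-5-en-2-yn-4-ol (racemic) | CC#CC(O)C=C(C)C | intermediate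
8 | 6-methylhept-5-en-2-yn-4-one | CC#CC(=O)C=C(C)C | intermediate
9 | 1-[3-(benzyloxy)-4,6-dimethoxy-2-methyl-6-(trimethylsilyloxy)cyclohexa-1,4-dien-1-yl]-3-methylbut-2-en-1-one (mixture of diastereomers, not isolated) | COC1(O[Si](C)(C)C)C=C(OC)C(OCc2ccccc2)C(C)=C1C(=O)C=C(C)C | intermediate
10 | 1-[3-(benzyloxy)-4-methoxy-2-methyl-6-(trimethylsilyloxy)phenyl]-3-methylbut-2-en-1-one (not isolated) | COc1cc(O[Si](C)(C)C)c(C(=O)C=C(C)C)c(C)c1OCc1ccccc1 | intermediate
11 | 1-[3-(benzyloxy)-6-hydroxy-4-methoxy-2-methylphenyl]-3-methylbut-2-en-1-one | COc1cc(O)c(C(=O)C=C(C)C)c(C)c1OCc1ccccc1 | intermediate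
12 | 6-(benzyloxy)-7-methoxy-2,2,5-trimethylchroman-4-one | COc1cc2OC(C)(C)CC(=O)c2c(C)c1OCc1ccccc1 | intermediate
13 | 6-hydroxy-7-methoxy-2,2,5-trimethylchroman-4-one | COc1cc2OC(C)(C)CC(=O)c2c(C)c1O | intermediate
14 | 1-fluoro-3-methoxy-5-methylbenzene | COc1cc(C)cc(F)c1 | starting material
15 | (2-fluoro-6-methoxy-4-methylphenyl)lithium (not isolated) | COc1cc(C)cc(F)c1[Li] | intermediate
16 | 2-fluoro-6-methoxy-4-methylbenzaldehyde | COc1cc(C)cc(F)c1C=O | intermediate
17 | 3-bromo-2-fluoro-6-methoxy-4-methylbenzaldehyde | COc1cc(C)c(Br)c(F)c1C=O | intermediate
18 | benzyl 2-fluoro-3-formyl-4-methoxy-6-methylbenzoate | COc1cc(C)c(C(=O)OCc2ccccc2)c(F)c1C=O | intermediate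
19 | benzyl 3-formyl-4-methoxy-2-[(7-methoxy-2,2,5-trimethyl-4-oxochroman-6-yl)oxy]-6-methylbenzoate | COc1cc(C)c(C(=O)OCc2ccccc2)c(Oc2c(C)c3C(=O)CC(C)(C)Oc3cc2OC)c1C=O | intermediate
20 | 3-formyl-4-hydroxy-2-[(7-hydroxy-2,2,5-trimethyl-4-oxochroman-6-yl)oxy]-6-methylbenzoic acid | Cc1cc(O)c(C=O)c(Oc2c(C)c3C(=O)CC(C)(C)Oc3cc2O)c1C(=O)O | intermediate
21 | mixed anhydride of 20 with trifluoroacetic acid (not isolated) | Cc1cc(O)c(C=O)c(Oc2c(C)c3C(=O)CC(C)(C)Oc3cc2O)c1C(=O)OC(=O)C(F)(F)F | intermediate
22 | mollicellin A | Cc1cc(O)c(C=O)c2c1C(=O)Oc1cc3c(c(C)c1O2)C(=O)CC(C)(C)O3 | target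

Total step count: 13. Longest linear sequence: 8 steps (1, 2, 5, 6, 7, 11, 12, 13).

Steps most likely to fail

Step 5. The cycloaddition may be too slow. Both diene termini are substituted, the alkyne is internal, and its carbonyl is weakened by cross-conjugation with the dimethylvinyl group. Thermal decay or hydrolysis of the silyl ketene acetal and unselective consumption of the dienone could then take over. The fallback sets out from 4 and keeps the same ring B construction, but uses the smaller and more electrophilic commercial pent-3-yn-2-one as the two-carbon partner. After the same acidic work-up this should give 1-[3-(benzyloxy)-6-hydroxy-4-methoxy-2-methylphenyl]ethan-1-one F1. Ring D is then built separately by Kabbe condensation of F1 with acetone (pyrrolidine, MeOH, reflux), an enamine aldol condensation followed by oxa-Michael closure. This comes back to the route at 12.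

Step 11. Ether formation between a di-ortho-substituted phenoxide and a di-ortho-substituted fluoride may stall for steric reasons. Transfer of the benzyl group from the ester to the phenoxide would then have time to compete. The fallback sets out from 13 and 17 and reverses the order of ether formation and carbonylation. Bromide 17 carries no ester, so it tolerates forcing SNAr conditions (K2CO3, DMA, 120 °C). The fluoride ortho to the formyl group is the only activated leaving group, and the product should be 3-bromo-6-methoxy-4-methyl-2-[(7-methoxy-2,2,5-trimethyl-4-oxochroman-6-yl)oxy]benzaldehyde F2. Alkoxycarbonylation of F2 (Pd(OAc)2, di(1-adamantyl)-n-butylphosphine, CO 10 bar, BnOH, Et3N, 110 °C) comes back to the route at 19.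

Step 12. The non-chelated methyl ether para to the ketone needs the most forcing conditions of the three groups. During that time the tertiary ether of ring D may open or the formyl group may be halogenated, and cleavage may stay incomplete. The fallback sets out from 13 and removes this methyl group before the sensitive ring A is attached.
- NaSEt in DMF at 110 °C (SN2 demethylation para to the ketone, with no aldehyde, ester or activated diaryl ether yet present) should give 6,7-dihydroxy-2,2,5-trimethylchroman-4-one F3.
- The more acidic and less hindered 7-hydroxyl is then alkylated selectively (MOMCl, 1 equiv, iPr2NEt, CH2Cl2, 0 °C), as with 3,4-dihydroxyaryl carbonyl compounds, to give 6-hydroxy-7-(methoxymethoxy)-2,2,5-trimethylchroman-4-one F4.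
- SNAr with 18 under the conditions of step 11 gives benzyl 3-formyl-4-methoxy-2-{[7-(methoxymethoxy)-2,2,5-trimethyl-4-oxochroman-6-yl]oxy}-6-methylbenzoate F5.
- BCl3 (CH2Cl2, −78 °C to 0 °C) removes the acetal, the benzyl ester and the chelated methyl ether, all of them easy substrates at low temperature, and comes back to the route at 20.

Further compounds
F1 | step 5 | 1-[3-(benzyloxy)-6-hydroxy-4-methoxy-2-methylphenyl]ethan-1-one | COc1cc(O)c(C(C)=O)c(C)c1OCc1ccccc1
F2 | step 11 | 3-bromo-6-methoxy-4-methyl-2-[(7-methoxy-2,2,5-trimethyl-4-oxochroman-6-yl)oxy]benzaldehyde | COc1cc(C)c(Br)c(Oc2c(C)c3C(=O)CC(C)(C)Oc3cc2OC)c1C=O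
F3 | step 12 | 6,7-dihydroxy-2,2,5-trimethylchroman-4-one | Cc1c(O)c(O)cc2OC(C)(C)CC(=O)c12
F4 | step 12 | 6-hydroxy-7-(methoxymethoxy)-2,2,5-trimethylchroman-4-one | COCOc1cc2OC(C)(C)CC(=O)c2c(C)c1O
F5 | step 12 | benzyl 3-formyl-4-methoxy-2-{[7-(methoxymethoxy)-2,2,5-trimethyl-4-oxochroman-6-yl]oxy}-6-methylbenzoate | COCOc1cc2OC(C)(C)CC(=O)c2c(C)c1Oc1c(C=O)c(OC)cc(C)c1C(=O)OCc1ccccc1
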